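## The problem

The target **38** is an all-ether phlorotannin: eight benzene rings (A to H, lettered from the 2,4,6-trihydroxyphenyl end) joined in a line by seven diaryl ether oxygens and carrying 21 free hydroxyls. There is no ring-to-ring C–C bond and no stereocentre, so nothing has to be controlled stereochemically. The task is the ordered, regiocontrolled formation of seven aryl–O–aryl bonds.

The ethers differ greatly in hindrance. In the D–E ether both carbons are flanked by two oxygen substituents (tetra-ortho). The B–C ether is tri-ortho. In the A–B, C–D and G–H ethers one carbon is doubly flanked. Only the two bonds to ring F are nearly unhindered.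

Every ring is electron-rich, so nucleophilic aromatic substitution is possible only where a convertible acceptor is placed on purpose. The free polyphenol, with five pyrogallol-type rings, is oxidised by air and base. All hydroxyls must therefore stay masked to the last step, and the masks must survive phenoxides, fluoride, copper, peracid and organolithium reagents.

Two motifs recur. Rings C, E and G are the same 1,2-dioxy-3,4,5-trihydroxybenzene, and rings B and D are the same 2,6-dihydroxy-1,4-dioxybenzene.

The enabling feature is ring F. Its ether oxygens sit on C1 (to ring E) and C5 (to ring G), meta to each other, and the hydroxyl on C4 is para to C1 and ortho to C5. A formyl group on C4 activates both ether carbons towards phenoxides and is afterwards turned into that hydroxyl by Dakin oxidation.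

## Retrosynthesis

**38 to 37.** The 21 O–CH3 bonds of the henicosamethyl ether **37** are cut last. Methyl is chosen over benzyl because every building block is purchasable as its methyl ether and methyl ethers tolerate all reagents of the route. The forward step must cleave 21 alkyl ethers and leave the seven diaryl ethers intact.

**37 to 24 and 35.** The ether between ring C and ring D is cut at the ring D carbon, dividing the octamer into the five-ring ortho-silylaryl triflate **24** and the three-ring phenol **35**. Three things favour this cut over its neighbours: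
- The ring D carbon has hydrogen on both sides, and the adjacent carbon bears hydrogen next to a methoxy group, so ring D can be used as the 3-methoxyaryne **36**.
- The B–C ether (tri-ortho, ring B carbon between two methoxy groups) and the D–E ether (tetra-ortho) cannot be formed from an aryne.
- The nucleophile, the flanked ring C hydroxyl of **35**, is too hindered to count on in a copper coupling of large fragments.

The forward reaction must add the phenoxide only at the aryne carbon remote from the methoxy group.

**24 to 16.** Triflate **24** comes from bromophenol **21** (silylation, retro-Brook shift, triflation), **21** from phenol **20**, and **20** from benzyl ether **19** by hydrogenolysis. Ether **19** comes from phenol **18** by methylation, and **18** from aldehyde **16** by Dakin oxidation. These steps change functional groups only. The oxidation is what makes the activating group of the key step traceless.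

**16 to 14, 2 and 7 (key disconnection).** Both ether bonds at ring F are cut, leading to the D–E phenol **14**, the G–H phenol **7** and 2,4-difluoro-6-methoxybenzaldehyde **2**. A dihalo ring F for two copper couplings would offer no handle to tell the two positions apart. Here the para and the ortho fluorine differ in hindrance and are taken one after the other. Two dimers and a seven-carbon aldehyde replace a pentamer. The forward reaction must place **14** para and **7** ortho to the formyl group.

**14 and 7 to 3, 11 and 4; 11 to 8; 2 to 1.** Each 2-aryloxy-3,4,5-trimethoxyphenol is cut at the flanked ring carbon–oxygen bond, and its free hydroxyl is traced back to a formyl group. Phenol **14** thus comes from aldehyde **12**, made from phenol **11** and bromo aldehyde **3**. Phenol **7** comes from aldehyde **5**, made from **3** and phenol **4**. One purchasable bromo aldehyde serves rings E and G. Its formyl group first activates the flanked bromide for copper and then becomes the phenol needed in the key step. The tetra-ortho D–E ether is placed here because the pieces are smallest. Phenol **11** is traced through aldehyde **9** to **8**. This fixes which oxygen carries the benzyl group without relying on selective mono-alkylation of a hydroquinone. Aldehyde **2** comes from **1** by methylation.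

**35 to 29 and 32; 29 to 25 and 26; 32 to 30.** Ring C needs the reverse arrangement: its terminal oxygen is bonded to ring B and its flanked oxygen is free. Phenol **35** is therefore traced to aldehyde **33**, made from the A–B phenol **29** and the isomeric bromo aldehyde **32** (bromine at the terminal carbon, formyl at the flanked one). Aldehyde **32** comes from **30** by formylation. Phenol **29** is traced to aldehyde **27**, made from bromo aldehyde **25** and phenol **26**. The same logic holds throughout: a formyl group activates a bromide and then becomes the next nucleophilic oxygen.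

## Roads not taken

**Alternative 1:** The cut is made inside ring A. Two C–C bonds of the ring are broken, so the A–B oxygen is already in place on the central carbon of the aryloxymalonate **A2**, and the other three ring carbons come from the keto diester **A3**.
- Forward step: sodium methoxide would bring about two Claisen-type acylations of the methylene carbons of **A3** by the ester carbons of **A2**, and the product would enolise to the phloroglucinol diester **A1**.
- Merits: the oxygen between two hydroxyls is set without any aryl–oxygen coupling, and ring A arrives with free hydroxyls.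
- Weak points: **A3** condenses with itself under alkoxide, and the alkoxy-substituted malonate is a poor acylating agent. The two ester groups of **A1** must be removed by hydrolysis and decarboxylation, and the free triol must be protected again before ring B can act as a nucleophile. Above all, it solves the least demanding ether and leaves the hindered D–E and B–C ethers and the union of the halves untouched.
- Comparison: it is better in one respect, since it avoids a copper coupling of the air-sensitive phenol **26** (step 14). Against that, the chosen plan reaches the A–B phenol **29** in two steps from purchasable **25** and **26**, and its key step forms two ether bonds at the centre of the molecule.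

**Alternative 2:** Both ether bonds of ring B are cut, and ring B becomes an arene activated by a cationic cyclopentadienylruthenium unit, complex **A5** (divalent ruthenium).
- Forward step: the phenoxide of **26** would displace the chloride with two hydrogen neighbours, and the phenoxide of **A6** the chloride between the two methoxy groups. This gives complex **A4**, from which the metal would be released by irradiation in acetonitrile.
- Merits: the cationic metal makes even the flanked chloride of an electron-rich ring reactive near room temperature, so the tri-ortho B–C ether forms under milder conditions than in step 17. No activating group remains on the ring.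
- Weak points: one equivalent of ruthenium per molecule; the order in which two activated chlorides react must be controlled; electrophilicity drops once the first aryloxy group is on; a photolytic decomplexation is needed; and the ring C partner **A6** must itself be made and later debenzylated. It delivers only the A–B–C third of the target.
- Comparison: as a way to the B–C ether it matches the copper route of steps 14 to 18 and is milder. The chosen plan sets against it catalytic copper, cheap reagents and an activator that ends as an oxygen the target needs.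

**Alternative 3:** The cut goes through ring E. The C–C bond between the carbon carrying the free hydroxyl and the neighbouring CH is broken, and ring E is traced to the cyclobutenone **A8**, in which the hindered D–O bond already sits on an sp2 carbon of the four-membered ring.
- Forward step: on heating, **A8** would open to a dienylketene, close by six-electron electrocyclisation (Moore ring expansion) and tautomerise to phenol **A7**, the 5-ethoxy analogue of the D–E phenol **14**.
- Merits: the tetra-ortho D–E ether, the hardest bond of the target, is never made by coupling at a flanked aryl carbon. The hindered phenoxide of **11** would be attached to a small, strongly electrophilic squaric acid derivative. **A7** could enter step 8 just as **14** does, since all alkyl ethers fall in the last step.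
- Weak points: **A8** needs several steps of squaric acid chemistry. These are attachment of the aryloxide, low-temperature addition of an alkoxyvinyllithium to one of two different carbonyl groups, and O-alkylation of the tertiary alkoxide. The aryloxy group is itself a leaving group towards the organolithium.
- Comparison: for the D–E bond this road is the safer one. The chosen plan sets against it that **14** is reached in two steps (6 and 7) from **11** and purchasable **3**, by the same copper/Dakin sequence used three more times in the route, and that a fallback for step 6 is provided.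

Key step: step 8

Remark: the target has no stereocentre and its ether bonds are taken to rotate freely, so no stereochemical element has to be set; compounds 1, 3, 4, 8, 25, 26 and 30 are taken as purchasable.

## Route

Step 1
Reactants: 1 2,4-difluoro-6-hydroxybenzaldehyde
Product: 2 2,4-difluoro-6-methoxybenzaldehyde
Conditions: MeI, K2CO3, acetone, rt
Reagents that add atoms: iodomethane, CI
Why: Williamson O-methylation of an acidic, formyl-conjugated phenol; at room temperature alkylation should be far faster than displacement of fluoride by the phenoxide.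

Step 2
Reactants: 3 2-bromo-3,4,5-trimethoxybenzaldehyde; 4 3,4,5-trimethoxyphenol
Product: 5 3,4,5-trimethoxy-2-(3,4,5-trimethoxyphenoxy)benzaldehyde
Conditions: CuI (10 mol%), picolinic acid (20 mol%), K3PO4, DMSO, 90 °C, argon
Reagents that add atoms: none
Why: Ullmann diaryl ether synthesis; the ortho-formyl group makes the flanked C–Br bond electron-poor and the phenol is unhindered.

Step 3
Reactants: 5 3,4,5-trimethoxy-2-(3,4,5-trimethoxyphenoxy)benzaldehyde
Product: 7 3,4,5-trimethoxy-2-(3,4,5-trimethoxyphenoxy)phenol (rings G–H), via aryl formate 6 (not isolated)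
Conditions: mCPBA, CH2Cl2, 0 °C to rt; aq. NaHCO3 wash; then K2CO3 (cat.), MeOH, rt
Reagents that add atoms: meta-chloroperoxybenzoic acid, OOC(=O)c1cccc(Cl)c1
Why: Dakin-type Baeyer–Villiger oxidation; the electron-rich aryl group (ortho-aryloxy, para-methoxy) migrates in preference to hydride, and the formate is cleaved by methanolysis.

Step 4
Reactants: 8 4-hydroxy-2,6-dimethoxybenzaldehyde
Product: 9 4-(benzyloxy)-2,6-dimethoxybenzaldehyde
Conditions: BnBr, K2CO3, DMF, rt to 50 °C
Reagents that add atoms: benzyl bromide, BrCc1ccccc1
Why: Williamson benzylation of the only hydroxyl, which is acidified by the para-formyl group.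

Step 5
Reactants: 9 4-(benzyloxy)-2,6-dimethoxybenzaldehyde
Product: 11 4-(benzyloxy)-2,6-dimethoxyphenol, via aryl formate 10 (not isolated)
Conditions: mCPBA, CH2Cl2, 0 °C to rt; aq. NaHCO3 wash; then K2CO3 (cat.), MeOH, rt
Reagents that add atoms: meta-chloroperoxybenzoic acid, OOC(=O)c1cccc(Cl)c1
Why: Dakin-type Baeyer–Villiger oxidation of a 2,4,6-trioxygenated benzaldehyde, whose aryl group has a high migratory aptitude; the formyl position fixes the free hydroxyl between the two methoxy groups.

Step 6
Reactants: 11 4-(benzyloxy)-2,6-dimethoxyphenol; 3 2-bromo-3,4,5-trimethoxybenzaldehyde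
Product: 12 2-[4-(benzyloxy)-2,6-dimethoxyphenoxy]-3,4,5-trimethoxybenzaldehyde
Conditions: CuI (20 mol%), picolinic acid (40 mol%), K3PO4, DMSO, 120 °C, argon
Reagents that add atoms: none
Why: Ullmann coupling under the CuI/picolinic acid conditions used for hindered partners; the ortho-formyl group activates the bromide, and all four ortho substituents are methoxy or formyl groups that can turn out of the way. The hardest ether is made on the smallest fragments.

Step 7
Reactants: 12 2-[4-(benzyloxy)-2,6-dimethoxyphenoxy]-3,4,5-trimethoxybenzaldehyde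
Product: 14 2-[4-(benzyloxy)-2,6-dimethoxyphenoxy]-3,4,5-trimethoxyphenol (rings D–E), via aryl formate 13 (not isolated)
Conditions: mCPBA, CH2Cl2, 0 °C to rt; aq. NaHCO3 wash; then K2CO3 (cat.), MeOH, rt
Reagents that add atoms: meta-chloroperoxybenzoic acid, OOC(=O)c1cccc(Cl)c1
Why: Dakin-type Baeyer–Villiger oxidation as in step 3; the benzyl and methyl ethers are inert to the peracid at room temperature.

Step 8
Reactants: 14 D–E phenol; 2 2,4-difluoro-6-methoxybenzaldehyde; 7 G–H phenol
Product: 16 4-{2-[4-(benzyloxy)-2,6-dimethoxyphenoxy]-3,4,5-trimethoxyphenoxy}-2-methoxy-6-[3,4,5-trimethoxy-2-(3,4,5-trimethoxyphenoxy)phenoxy]benzaldehyde (rings D–E–F–G–H), via fluoro aldehyde 15 (not isolated)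
Conditions: 14 (1.0 equiv), 2 (1.0 equiv), K2CO3, DMSO, 30 °C; then 7 (1.1 equiv), K2CO3, 100 °C
Reagents that add atoms: none
Why: Each ether bond forms by addition–elimination: the potassium phenoxide adds to a fluorine-bearing carbon, the Meisenheimer anion is stabilised by delocalisation onto the formyl oxygen (para for C4, ortho for C2), and fluoride leaves. The closest known reaction type is the displacement of fluoride from 2- and 4-fluorobenzaldehydes by phenoxides, with later oxidation of the aldehyde to a phenol. No ring is closed and no stereocentre is formed. The selectivity needed is site selectivity: the phenoxide of 14 must take the C4 fluorine and leave the C2 fluorine for 7. The substrate secures this because C4 lies between two hydrogens whereas C2 lies next to the formyl group, the ortho-aryloxy phenoxide is bulky, and the free potassium phenoxide in DMSO has no chelation to the carbonyl oxygen that could deliver it to the ortho position. After the first substitution the new para-aryloxy group donates into the ring, so 15 should not react further at 30 °C and one equivalent of 14 is consumed before 7 is added. The second substitution has only one fluoride left and is driven at 100 °C; the 6-methoxy group is a far poorer leaving group and stays.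

Step 9
Reactants: 16 pentaaryl aldehyde (rings D–E–F–G–H)
Product: 18 4-{2-[4-(benzyloxy)-2,6-dimethoxyphenoxy]-3,4,5-trimethoxyphenoxy}-2-methoxy-6-[3,4,5-trimethoxy-2-(3,4,5-trimethoxyphenoxy)phenoxy]phenol, via aryl formate 17 (not isolated)
Conditions: mCPBA, CH2Cl2, 0 °C to rt; aq. NaHCO3 wash; then K2CO3 (cat.), MeOH, rt
Reagents that add atoms: meta-chloroperoxybenzoic acid, OOC(=O)c1cccc(Cl)c1
Why: Dakin-type Baeyer–Villiger oxidation; the formyl group sits between a methoxy and an aryloxy group, so the aryl group migrates and the activator of step 8 becomes the C4 oxygen of ring F.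

Step 10
Reactants: 18 pentaaryl phenol (free hydroxyl on ring F)
Product: 19 5-{2-[4-(benzyloxy)-2,6-dimethoxyphenoxy]-3,4,5-trimethoxyphenoxy}-1,2-dimethoxy-3-[3,4,5-trimethoxy-2-(3,4,5-trimethoxyphenoxy)phenoxy]benzene
Conditions: MeI, K2CO3, DMF, 40 °C
Reagents that add atoms: iodomethane, CI
Why: Williamson methylation; the small electrophile reaches the flanked phenoxide, and the ring F oxygen then matches all other masked hydroxyls.

Step 11
Reactants: 19 pentaaryl benzyl ether
Product: 20 4-(6-{3,4-dimethoxy-5-[3,4,5-trimethoxy-2-(3,4,5-trimethoxyphenoxy)phenoxy]phenoxy}-2,3,4-trimethoxyphenoxy)-3,5-dimethoxyphenol (ring D phenol)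
Conditions: H2 (1 atm), 10% Pd/C, EtOAc–MeOH, rt
Reagents that add atoms: none
Why: Hydrogenolysis of the single benzyl ether; methyl and diaryl ethers are untouched.

Step 12
Reactants: 20 ring D phenol
Product: 21 2-bromo-4-(6-{3,4-dimethoxy-5-[3,4,5-trimethoxy-2-(3,4,5-trimethoxyphenoxy)phenoxy]phenoxy}-2,3,4-trimethoxyphenoxy)-3,5-dimethoxyphenol
Conditions: NBS (1.0 equiv), i-Pr2NH (cat.), CH2Cl2, −78 to 0 °C
Reagents that add atoms: N-bromosuccinimide, BrN1C(=O)CCC1=O
Why: Amine-mediated ortho-bromination of a phenol; the N-bromoamine formed in the flask reacts through the hydrogen-bonded phenol and so should prefer ring D over the aryl ether rings. The para position is blocked and the two ortho positions are equivalent.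

Step 13
Reactants: 21 ring D ortho-bromophenol
Product: 24 4-(6-{3,4-dimethoxy-5-[3,4,5-trimethoxy-2-(3,4,5-trimethoxyphenoxy)phenoxy]phenoxy}-2,3,4-trimethoxyphenoxy)-3,5-dimethoxy-2-(trimethylsilyl)phenyl trifluoromethanesulfonate, via trimethylsilyl ether 22 (not isolated), via lithium 2-silylphenoxide 23 (not isolated)
Conditions: HMDS, THF, 65 °C, then evaporation; n-BuLi, THF, −78 °C; Tf2O, −78 °C to rt
Reagents that add atoms: hexamethyldisilazane, C[Si](C)(C)N[Si](C)(C)C; trifluoromethanesulfonic anhydride, FC(F)(F)S(=O)(=O)OS(=O)(=O)C(F)(F)F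
Why: Standard route to ortho-silylaryl triflates: O-silylation, bromine–lithium exchange, 1,3 oxygen-to-carbon silyl shift (retro-Brook rearrangement) and triflation of the phenoxide. Bromine–lithium exchange at −78 °C is faster than ortho-lithiation of the methoxyarenes.

Step 14
Reactants: 25 4-bromo-2,6-dimethoxybenzaldehyde; 26 2,4,6-trimethoxyphenol
Product: 27 2,6-dimethoxy-4-(2,4,6-trimethoxyphenoxy)benzaldehyde
Conditions: CuI (10 mol%), picolinic acid (20 mol%), K3PO4, DMSO, 100 °C, argon
Reagents that add atoms: none
Why: Ullmann coupling of a hindered phenol with an unhindered bromide activated by the para-formyl group; air is excluded because 26 is easily oxidised.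

Step 15
Reactants: 27 2,6-dimethoxy-4-(2,4,6-trimethoxyphenoxy)benzaldehyde
Product: 29 2,6-dimethoxy-4-(2,4,6-trimethoxyphenoxy)phenol (rings A–B), via aryl formate 28 (not isolated)
Conditions: mCPBA, CH2Cl2, 0 °C to rt; aq. NaHCO3 wash; then K2CO3 (cat.), MeOH, rt
Reagents that add atoms: meta-chloroperoxybenzoic acid, OOC(=O)c1cccc(Cl)c1
Why: Dakin-type Baeyer–Villiger oxidation of a 2,6-dimethoxy-4-aryloxybenzaldehyde; it places the free hydroxyl between the two methoxy groups of ring B.

Step 16
Reactants: 30 5-bromo-1,2,3-trimethoxybenzene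
Product: 32 6-bromo-2,3,4-trimethoxybenzaldehyde, via chloro(methoxy)methyl arene 31 (not isolated)
Conditions: Cl2CHOMe, TiCl4, CH2Cl2, 0 °C; then H2O
Reagents that add atoms: dichloromethyl methyl ether, COC(Cl)Cl; water, O
Why: Rieche formylation; the two free ring positions are equivalent, each ortho to one methoxy group and para to another, so only one aldehyde can form.

Step 17
Reactants: 29 A–B phenol; 32 6-bromo-2,3,4-trimethoxybenzaldehyde
Product: 33 6-[2,6-dimethoxy-4-(2,4,6-trimethoxyphenoxy)phenoxy]-2,3,4-trimethoxybenzaldehyde
Conditions: CuI (20 mol%), picolinic acid (40 mol%), K3PO4, DMSO, 110 °C, argon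
Reagents that add atoms: none
Why: Ullmann coupling; the bromide has the activating formyl group on one side and hydrogen on the other, so this tri-ortho ether is less congested than that of step 6.

Step 18
Reactants: 33 A–B–C aldehyde
Product: 35 6-[2,6-dimethoxy-4-(2,4,6-trimethoxyphenoxy)phenoxy]-2,3,4-trimethoxyphenol (rings A–B–C), via aryl formate 34 (not isolated)
Conditions: mCPBA, CH2Cl2, 0 °C to rt; aq. NaHCO3 wash; then K2CO3 (cat.), MeOH, rt
Reagents that add atoms: meta-chloroperoxybenzoic acid, OOC(=O)c1cccc(Cl)c1
Why: Dakin-type Baeyer–Villiger oxidation; the formyl group between an aryloxy and a methoxy group becomes the flanked hydroxyl of ring C.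

Step 19
Reactants: 24 pentaaryl ortho-silylaryl triflate; 35 A–B–C phenol
Product: 37 henicosamethyl ether of the target (rings A to H, every hydroxyl of 38 as methoxy), via ring D aryne 36 (not isolated)
Conditions: 35 (1.5 equiv), CsF (3 equiv), MeCN, rt
Reagents that add atoms: none
Why: Aryne O-arylation of a phenol; fluoride attacks silicon, triflate leaves, and the cesium phenoxide of 35 adds to the 3-methoxyaryne 36 at the carbon remote from the methoxy group, where the developing carbanion lies next to the inductively withdrawing oxygen. The new ether carbon on ring D has only hydrogen neighbours, so the hindered phenoxide should be accommodated at room temperature.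

Step 20
Reactants: 37 henicosamethyl ether
Product: 38 target octamer (rings A to H, 21 free hydroxyls)
Conditions: BBr3 (excess), CH2Cl2, −78 °C to rt, argon; then MeOH, H2O
Reagents that add atoms: none
Why: Lewis-acid ether cleavage; boron binds each methoxy oxygen and bromide attacks the methyl carbon, whereas the diaryl ethers offer only sp2 carbons and stay intact. The aryloxyboron species are hydrolysed on quenching under argon.

## Compound list

1 | 2,4-difluoro-6-hydroxybenzaldehyde | O=Cc1c(O)cc(F)cc1F | starting material
2 | 2,4-difluoro-6-methoxybenzaldehyde | COc1cc(F)cc(F)c1C=O | intermediate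
3 | 2-bromo-3,4,5-trimethoxybenzaldehyde | COc1cc(C=O)c(Br)c(OC)c1OC | starting material
4 | 3,4,5-trimethoxyphenol | COc1cc(O)cc(OC)c1OC | starting material
5 | 3,4,5-trimethoxy-2-(3,4,5-trimethoxyphenoxy)benzaldehyde | COc1cc(Oc2c(C=O)cc(OC)c(OC)c2OC)cc(OC)c1OC | intermediate
6 | 3,4,5-trimethoxy-2-(3,4,5-trimethoxyphenoxy)phenyl formate (formed in the flask) | COc1cc(Oc2c(OC=O)cc(OC)c(OC)c2OC)cc(OC)c1OC | intermediate
7 | 3,4,5-trimethoxy-2-(3,4,5-trimethoxyphenoxy)phenol | COc1cc(Oc2c(O)cc(OC)c(OC)c2OC)cc(OC)c1OC | intermediate
8 | 4-hydroxy-2,6-dimethoxybenzaldehyde | COc1cc(O)cc(OC)c1C=O | starting material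
9 | 4-(benzyloxy)-2,6-dimethoxybenzaldehyde | COc1cc(OCc2ccccc2)cc(OC)c1C=O | intermediate
10 | 4-(benzyloxy)-2,6-dimethoxyphenyl formate (formed in the flask) | COc1cc(OCc2ccccc2)cc(OC)c1OC=O | intermediate
11 | 4-(benzyloxy)-2,6-dimethoxyphenol | COc1cc(OCc2ccccc2)cc(OC)c1O | intermediate
12 | 2-[4-(benzyloxy)-2,6-dimethoxyphenoxy]-3,4,5-trimethoxybenzaldehyde | O=Cc1cc(OC)c(OC)c(OC)c1Oc1c(OC)cc(OCc2ccccc2)cc1OC | intermediate
13 | 2-[4-(benzyloxy)-2,6-dimethoxyphenoxy]-3,4,5-trimethoxyphenyl formate (formed in the flask) | O=COc1cc(OC)c(OC)c(OC)c1Oc1c(OC)cc(OCc2ccccc2)cc1OC | intermediate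
14 | 2-[4-(benzyloxy)-2,6-dimethoxyphenoxy]-3,4,5-trimethoxyphenol | Oc1cc(OC)c(OC)c(OC)c1Oc1c(OC)cc(OCc2ccccc2)cc1OC | intermediate
15 | 4-{2-[4-(benzyloxy)-2,6-dimethoxyphenoxy]-3,4,5-trimethoxyphenoxy}-2-fluoro-6-methoxybenzaldehyde (formed in the flask) | COc1cc(Oc2cc(OC)c(OC)c(OC)c2Oc2c(OC)cc(OCc3ccccc3)cc2OC)cc(F)c1C=O | intermediate
16 | 4-{2-[4-(benzyloxy)-2,6-dimethoxyphenoxy]-3,4,5-trimethoxyphenoxy}-2-methoxy-6-[3,4,5-trimethoxy-2-(3,4,5-trimethoxyphenoxy)phenoxy]benzaldehyde | COc1cc(Oc2cc(OC)c(OC)c(OC)c2Oc2c(OC)cc(OCc3ccccc3)cc2OC)cc(Oc2cc(OC)c(OC)c(OC)c2Oc2cc(OC)c(OC)c(OC)c2)c1C=O | intermediate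
17 | aryl formate of 16, formyl replaced by formyloxy (formed in the flask) | COc1cc(Oc2cc(OC)c(OC)c(OC)c2Oc2c(OC)cc(OCc3ccccc3)cc2OC)cc(Oc2cc(OC)c(OC)c(OC)c2Oc2cc(OC)c(OC)c(OC)c2)c1OC=O | intermediate
18 | 4-{2-[4-(benzyloxy)-2,6-dimethoxyphenoxy]-3,4,5-trimethoxyphenoxy}-2-methoxy-6-[3,4,5-trimethoxy-2-(3,4,5-trimethoxyphenoxy)phenoxy]phenol | COc1cc(Oc2cc(OC)c(OC)c(OC)c2Oc2c(OC)cc(OCc3ccccc3)cc2OC)cc(Oc2cc(OC)c(OC)c(OC)c2Oc2cc(OC)c(OC)c(OC)c2)c1O | intermediate
19 | 5-{2-[4-(benzyloxy)-2,6-dimethoxyphenoxy]-3,4,5-trimethoxyphenoxy}-1,2-dimethoxy-3-[3,4,5-trimethoxy-2-(3,4,5-trimethoxyphenoxy)phenoxy]benzene | COc1cc(Oc2cc(OC)c(OC)c(OC)c2Oc2c(OC)cc(OCc3ccccc3)cc2OC)cc(Oc2cc(OC)c(OC)c(OC)c2Oc2cc(OC)c(OC)c(OC)c2)c1OC | intermediate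
20 | 4-(6-{3,4-dimethoxy-5-[3,4,5-trimethoxy-2-(3,4,5-trimethoxyphenoxy)phenoxy]phenoxy}-2,3,4-trimethoxyphenoxy)-3,5-dimethoxyphenol | COc1cc(Oc2cc(OC)c(OC)c(OC)c2Oc2c(OC)cc(O)cc2OC)cc(Oc2cc(OC)c(OC)c(OC)c2Oc2cc(OC)c(OC)c(OC)c2)c1OC | intermediate
21 | 2-bromo-4-(6-{3,4-dimethoxy-5-[3,4,5-trimethoxy-2-(3,4,5-trimethoxyphenoxy)phenoxy]phenoxy}-2,3,4-trimethoxyphenoxy)-3,5-dimethoxyphenol | COc1cc(Oc2cc(OC)c(OC)c(OC)c2Oc2c(OC)cc(O)c(Br)c2OC)cc(Oc2cc(OC)c(OC)c(OC)c2Oc2cc(OC)c(OC)c(OC)c2)c1OC | intermediate
22 | O-trimethylsilyl ether of 21 (formed in the flask) | COc1cc(Oc2cc(OC)c(OC)c(OC)c2Oc2c(OC)cc(O[Si](C)(C)C)c(Br)c2OC)cc(Oc2cc(OC)c(OC)c(OC)c2Oc2cc(OC)c(OC)c(OC)c2)c1OC | intermediate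
23 | lithium phenoxide of ring D carrying trimethylsilyl in place of bromine (formed in the flask) | [Li+].COc1cc(Oc2cc(OC)c(OC)c(OC)c2Oc2c(OC)cc([O-])c([Si](C)(C)C)c2OC)cc(Oc2cc(OC)c(OC)c(OC)c2Oc2cc(OC)c(OC)c(OC)c2)c1OC | intermediate
24 | 4-(6-{3,4-dimethoxy-5-[3,4,5-trimethoxy-2-(3,4,5-trimethoxyphenoxy)phenoxy]phenoxy}-2,3,4-trimethoxyphenoxy)-3,5-dimethoxy-2-(trimethylsilyl)phenyl trifluoromethanesulfonate | COc1cc(Oc2cc(OC)c(OC)c(OC)c2Oc2c(OC)cc(OS(=O)(=O)C(F)(F)F)c([Si](C)(C)C)c2OC)cc(Oc2cc(OC)c(OC)c(OC)c2Oc2cc(OC)c(OC)c(OC)c2)c1OC | intermediate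
25 | 4-bromo-2,6-dimethoxybenzaldehyde | COc1cc(Br)cc(OC)c1C=O | starting material
26 | 2,4,6-trimethoxyphenol | COc1cc(OC)c(O)c(OC)c1 | starting material
27 | 2,6-dimethoxy-4-(2,4,6-trimethoxyphenoxy)benzaldehyde | COc1cc(OC)c(Oc2cc(OC)c(C=O)c(OC)c2)c(OC)c1 | intermediate
28 | 2,6-dimethoxy-4-(2,4,6-trimethoxyphenoxy)phenyl formate (formed in the flask) | COc1cc(OC)c(Oc2cc(OC)c(OC=O)c(OC)c2)c(OC)c1 | intermediate
29 | 2,6-dimethoxy-4-(2,4,6-trimethoxyphenoxy)phenol | COc1cc(OC)c(Oc2cc(OC)c(O)c(OC)c2)c(OC)c1 | intermediate
30 | 5-bromo-1,2,3-trimethoxybenzene | COc1cc(Br)cc(OC)c1OC | starting material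
31 | 1-bromo-2-[chloro(methoxy)methyl]-3,4,5-trimethoxybenzene, racemic (formed in the flask) | COC(Cl)c1c(Br)cc(OC)c(OC)c1OC | intermediate
32 | 6-bromo-2,3,4-trimethoxybenzaldehyde | COc1cc(Br)c(C=O)c(OC)c1OC | intermediate
33 | 6-[2,6-dimethoxy-4-(2,4,6-trimethoxyphenoxy)phenoxy]-2,3,4-trimethoxybenzaldehyde | COc1cc(OC)c(Oc2cc(OC)c(Oc3cc(OC)c(OC)c(OC)c3C=O)c(OC)c2)c(OC)c1 | intermediate
34 | 6-[2,6-dimethoxy-4-(2,4,6-trimethoxyphenoxy)phenoxy]-2,3,4-trimethoxyphenyl formate (formed in the flask) | COc1cc(OC)c(Oc2cc(OC)c(Oc3cc(OC)c(OC)c(OC)c3OC=O)c(OC)c2)c(OC)c1 | intermediate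
35 | 6-[2,6-dimethoxy-4-(2,4,6-trimethoxyphenoxy)phenoxy]-2,3,4-trimethoxyphenol | COc1cc(OC)c(Oc2cc(OC)c(Oc3cc(OC)c(OC)c(OC)c3O)c(OC)c2)c(OC)c1 | intermediate
36 | ring D aryne: 24 without the trimethylsilyl and triflate groups, triple bond between the two carbons that carried them (formed in the flask) | COc1cc(Oc2cc(OC)c(OC)c(OC)c2OC2=C(OC)C#CC=C2OC)cc(Oc2cc(OC)c(OC)c(OC)c2Oc2cc(OC)c(OC)c(OC)c2)c1OC | intermediate
37 | henicosamethyl ether of the target (rings A to H, all 21 hydroxyls as methoxy) | COc1cc(OC)c(Oc2cc(OC)c(Oc3cc(OC)c(OC)c(OC)c3Oc3cc(OC)c(Oc4c(Oc5cc(OC)c(OC)c(Oc6cc(OC)c(OC)c(OC)c6Oc6cc(OC)c(OC)c(OC)c6)c5)cc(OC)c(OC)c4OC)c(OC)c3)c(OC)c2)c(OC)c1 | intermediate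
38 | target octamer CNP0309601.0 (rings A to H, 21 free hydroxyls) | Oc1cc(O)c(Oc2cc(O)c(Oc3cc(O)c(O)c(O)c3Oc3cc(O)c(Oc4c(Oc5cc(O)c(O)c(Oc6cc(O)c(O)c(O)c6Oc6cc(O)c(O)c(O)c6)c5)cc(O)c(O)c4O)c(O)c3)c(O)c2)c(O)c1 | target

## Step count and least certain steps

Total: 20 steps in three branches (steps 1 to 13, steps 14 to 18, union and deprotection in steps 19 and 20). Longest linear sequence: 12 steps (steps 4 to 13, then 19 and 20, from **8** to **38**).

**Step 8 (key step).** The most likely failure is loss of site selectivity in the first substitution: partial attack of the phenoxide of **14** at the ortho fluorine would exchange the positions of the two dimers on ring F. The second displacement may also be slow, because the ring then carries a para-aryloxy donor.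
Fallback: the two sites are told apart by the kind of leaving group. The fallback sets out from phenols **7** and **14** and returns at **16**. 4-Bromo-2,6-difluorobenzaldehyde F1 is treated with one equivalent of NaOMe in MeOH to give 4-bromo-2-fluoro-6-methoxybenzaldehyde F2. Its single fluoride is displaced by the phenoxide of **7** (K2CO3, DMSO, 90 °C) to give 4-bromo-2-methoxy-6-[3,4,5-trimethoxy-2-(3,4,5-trimethoxyphenoxy)phenoxy]benzaldehyde F3. The bromide para to the formyl group is then coupled with **14** under CuI/picolinic acid/K3PO4 in DMSO to give **16**.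

**Step 6.** C–O bond formation at a carbon flanked by formyl and methoxy, with a 2,6-dimethoxyphenoxide, may be so slow that hydrodebromination of **3** and oxidative decomposition of the phenoxide take over.
Fallback: a carboxylate-directed Ullmann condensation, in which the ortho carboxylate binds copper next to the bromide. It sets out from **11** and returns at **12**. Phenol **11** and 2-bromo-3,4,5-trimethoxybenzoic acid F4 (Cu powder, CuI, K2CO3, DMF, 130 °C) give 2-[4-(benzyloxy)-2,6-dimethoxyphenoxy]-3,4,5-trimethoxybenzoic acid F5. BH3·THF reduces it to {2-[4-(benzyloxy)-2,6-dimethoxyphenoxy]-3,4,5-trimethoxyphenyl}methanol F6, and MnO2 in CH2Cl2 oxidises this to **12**.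

**Step 12.** Bromination may spread to the other activated rings (each has CH positions between two oxygens) or go on to the dibromide, because the difference between a phenol and a polyalkoxyarene is one of rate only.
Fallback: the silyl group is put in by directed ortho-metalation instead of electrophilic substitution. It sets out from **20** and returns at **24**. Diethylcarbamoyl chloride and NaH in THF give the N,N-diethylcarbamate of 20 F7. Treatment with s-BuLi/TMEDA in THF at −78 °C, where the carbamate and the neighbouring methoxy group acidify the same ring D position, followed by TMSCl, gives the ortho-trimethylsilyl carbamate F8. LiAlH4 in THF releases the ortho-trimethylsilyl phenol F9, which Tf2O and pyridine convert into **24**.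

**Step 19.** The aryne may be captured by fluoride or solvent faster than by the hindered phenoxide, or the phenoxide may attack the triflate at sulfur. In both cases the precious five-ring fragment is lost.
Fallback: the ether is closed by cross-coupling, in which the metal inserts at the unhindered ring D carbon. It sets out from **20** and returns at **37**. Tf2O and pyridine give the aryl triflate of 20 F10, which is coupled with **35** under Pd(OAc)2, a bulky di-tert-butyl biarylphosphine and K3PO4 in toluene at 100 °C (palladium-catalysed diaryl ether synthesis).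

**Step 20.** Cleavage of 21 ethers may stop short, and the free polyphenol may be lost by air oxidation during isolation.
Fallback: the product is derivatised, purified and released. It sets out from **37** and returns at **38**. After BBr3 (or molten pyridinium chloride at 190 °C if boron is retained by the pyrogallol rings), the crude product is acetylated at once (Ac2O, pyridine) to the henicosaacetate of the target F11. This is stable to air and silica and can be purified, and fractions still carrying methyl groups can be returned to the cleavage. HCl in degassed MeOH then removes the acetates to give **38**.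

## Further compounds

F1 | step 8 | 4-bromo-2,6-difluorobenzaldehyde | O=Cc1c(F)cc(Br)cc1F
F2 | step 8 | 4-bromo-2-fluoro-6-methoxybenzaldehyde | COc1cc(Br)cc(F)c1C=O
F3 | step 8 | 4-bromo-2-methoxy-6-[3,4,5-trimethoxy-2-(3,4,5-trimethoxyphenoxy)phenoxy]benzaldehyde | COc1cc(Br)cc(Oc2cc(OC)c(OC)c(OC)c2Oc2cc(OC)c(OC)c(OC)c2)c1C=O
F4 | step 6 | 2-bromo-3,4,5-trimethoxybenzoic acid | COc1cc(C(=O)O)c(Br)c(OC)c1OC
F5 | step 6 | 2-[4-(benzyloxy)-2,6-dimethoxyphenoxy]-3,4,5-trimethoxybenzoic acid | OC(=O)c1cc(OC)c(OC)c(OC)c1Oc1c(OC)cc(OCc2ccccc2)cc1OC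
F6 | step 6 | {2-[4-(benzyloxy)-2,6-dimethoxyphenoxy]-3,4,5-trimethoxyphenyl}methanol | OCc1cc(OC)c(OC)c(OC)c1Oc1c(OC)cc(OCc2ccccc2)cc1OC
F7 | step 12 | N,N-diethylcarbamate of 20 | COc1cc(Oc2cc(OC)c(OC)c(OC)c2Oc2c(OC)cc(OC(=O)N(CC)CC)cc2OC)cc(Oc2cc(OC)c(OC)c(OC)c2Oc2cc(OC)c(OC)c(OC)c2)c1OC
F8 | step 12 | ortho-trimethylsilyl N,N-diethylcarbamate of ring D | COc1cc(Oc2cc(OC)c(OC)c(OC)c2Oc2c(OC)cc(OC(=O)N(CC)CC)c([Si](C)(C)C)c2OC)cc(Oc2cc(OC)c(OC)c(OC)c2Oc2cc(OC)c(OC)c(OC)c2)c1OC
F9 | step 12 | ortho-trimethylsilyl phenol of ring D | COc1cc(Oc2cc(OC)c(OC)c(OC)c2Oc2c(OC)cc(O)c([Si](C)(C)C)c2OC)cc(Oc2cc(OC)c(OC)c(OC)c2Oc2cc(OC)c(OC)c(OC)c2)c1OC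
F10 | step 19 | aryl triflate of 20 | COc1cc(Oc2cc(OC)c(OC)c(OC)c2Oc2c(OC)cc(OS(=O)(=O)C(F)(F)F)cc2OC)cc(Oc2cc(OC)c(OC)c(OC)c2Oc2cc(OC)c(OC)c(OC)c2)c1OC
F11 | step 20 | henicosaacetate of the target | CC(=O)Oc1cc(OC(C)=O)c(Oc2cc(OC(C)=O)c(Oc3cc(OC(C)=O)c(OC(C)=O)c(OC(C)=O)c3Oc3cc(OC(C)=O)c(Oc4c(Oc5cc(OC(C)=O)c(OC(C)=O)c(Oc6cc(OC(C)=O)c(OC(C)=O)c(OC(C)=O)c6Oc6cc(OC(C)=O)c(OC(C)=O)c(OC(C)=O)c6)c5)cc(OC(C)=O)c(OC(C)=O)c4OC(C)=O)c(OC(C)=O)c3)c(OC(C)=O)c2)c(OC(C)=O)c1
A1 | alternative 1 | dimethyl 5-[4-(benzyloxy)-3,5-dimethoxyphenoxy]-2,4,6-trihydroxybenzene-1,3-dicarboxylate | COC(=O)c1c(O)c(Oc2cc(OC)c(OCc3ccccc3)c(OC)c2)c(O)c(C(=O)OC)c1O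
A2 | alternative 1 | dimethyl 2-[4-(benzyloxy)-3,5-dimethoxyphenoxy]propanedioate | COC(=O)C(Oc1cc(OC)c(OCc2ccccc2)c(OC)c1)C(=O)OC
A3 | alternative 1 | dimethyl 3-oxopentanedioate | COC(=O)CC(=O)CC(=O)OC
A4 | alternative 2 | cyclopentadienylruthenium hexafluorophosphate complex of the A–B–C triaryl diether, divalent ruthenium | COc1cc(OC)c(Oc2cc(OC)c(Oc3cc(OC)c(OC)c(OC)c3OCc3ccccc3)c(OC)c2)c(OC)c1.[cH-]1cccc1.[Ru+2].F[P-](F)(F)(F)(F)F
A5 | alternative 2 | cyclopentadienylruthenium hexafluorophosphate complex of 2,5-dichloro-1,3-dimethoxybenzene, divalent ruthenium | COc1cc(Cl)cc(OC)c1Cl.[cH-]1cccc1.[Ru+2].F[P-](F)(F)(F)(F)F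
A6 | alternative 2 | 2-(benzyloxy)-3,4,5-trimethoxyphenol | COc1cc(O)c(OCc2ccccc2)c(OC)c1OC
A7 | alternative 3 | 2-[4-(benzyloxy)-2,6-dimethoxyphenoxy]-5-ethoxy-3,4-dimethoxyphenol | Oc1cc(OCC)c(OC)c(OC)c1Oc1c(OC)cc(OCc2ccccc2)cc1OC
A8 | alternative 3 | 2-[4-(benzyloxy)-2,6-dimethoxyphenoxy]-4-(1-ethoxyethenyl)-3,4-dimethoxycyclobut-2-en-1-one, racemic | CCOC(=C)C1(OC)C(OC)=C(Oc2c(OC)cc(OCc3ccccc3)cc2OC)C1=O
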